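The cyclohexane ring of the target (numbered from C1, the CH–OAc carbon, through the sp2 carbon C2) is an ochtodane: quaternary C4 (CMe2) lies between C5 (CHBr) and C3 (CHCl), and C2 carries a 2-bromoethylidene group, the imprint of a bromonium-triggered cyclization of a myrcene-type triene. Everything rests on the C3–C4 disconnection. In one biomimetic operation Br2 converts an acyclic (4S,Z)-chlorodienyl acetate into the target: it closes the ring, places both bromine atoms, sets C3 and C5 from the acetoxy-bearing C1, and transposes the diene into the exocyclic allylic bromide. The precursor is an open-chain 1-chloro-2-substituted butadiene carrying a prenyl group, made in five steps.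

Key step: step 6

Assumption: bromonium ion formation at the trisubstituted alkene is reversible under the conditions of step 6, so that both faces of that alkene can funnel into the favoured chair.

Step 1
Reactants: 1 4-methylpent-3-enoic acid
Product: 3 N-methoxy-N,4-dimethylpent-3-enamide, via 1-(4-methylpent-3-enoyl)imidazole 2 (not isolated)
Conditions: CDI, CH2Cl2, 0 °C → rt; then MeNH(OMe)·HCl, rt
Reagents that add atoms: N,O-dimethylhydroxylamine hydrochloride, CNOC.Cl
Why: CDI turns the acid into the acyl imidazole 2, which the hydroxylamine aminolyses to the Weinreb amide (amide coupling), and the near-neutral medium should keep the β,γ double bond out of conjugation.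

Step 2
Reactants: 3 N-methoxy-N,4-dimethylpent-3-enamide
Product: 5 6-methylhept-5-en-1-yn-3-one, via bromomagnesium hemiaminal 4 (not isolated)
Conditions: HC≡CMgBr (2.5 equiv), THF, −20 → 0 °C; cold aq. NaHSO4
Reagents that add atoms: ethynylmagnesium bromide, C#C[Mg]Br
Why: Weinreb ketone synthesis: the chelated tetrahedral adduct 4 cannot collapse in the flask, so a single ethynyl group adds and the base-sensitive β,γ-unsaturated ynone is released only in the cold acidic quench, which also keeps the freed amine protonated.

Step 3
Reactants: 5 6-methylhept-5-en-1-yn-3-one
Product: 7 (S)-6-methylhept-5-en-1-yn-3-ol, via borinate ester 6 (not isolated)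
Conditions: (S)-Alpine-Borane (B-isopinocampheyl-9-BBN from (−)-α-pinene, 1.5 equiv, neat), rt; then CH3CHO; then HOCH2CH2NH2, Et2O, 0 °C
Reagents that add atoms: none
Why: Midland reduction: the trialkylborane transfers the hydride β to boron through a six-membered boat-like transition state with the slim ethynyl group next to the pinane methyl, so the reagent from (−)-α-pinene should give the (S)-carbinol as with other terminal ynones, and the isolated trisubstituted alkene is left alone.

Step 4
Reactants: 7 (S)-6-methylhept-5-en-1-yn-3-ol
Product: 9 (4S)-3-[(Z)-chloromethylidene]-7-methylocta-1,6-dien-4-ol, via dienylmagnesium alkoxide 8 (not isolated)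
Conditions: CH2=CHMgBr (3.5 equiv), CuI (15 mol%), THF, −10 °C → rt; then NCS, −30 → 0 °C; aq. NH4Cl
Reagents that add atoms: vinylmagnesium bromide, C=C[Mg]Br; N-chlorosuccinimide, O=C1CCC(=O)N1Cl
Why: Copper-catalysed anti-carbomagnesiation of a propargylic alkoxide: the magnesium alkoxide directs the vinyl group to the proximal alkyne carbon and magnesium to the terminal carbon cis to the carbinol (five-membered chelate 8), and NCS chlorinates that C–Mg bond with retention, which fixes the Z chloroalkene while the carbinol centre is untouched.

Step 5
Reactants: 9 (4S)-3-[(Z)-chloromethylidene]-7-methylocta-1,6-dien-4-ol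
Product: 10 (4S)-3-[(Z)-chloromethylidene]-7-methylocta-1,6-dien-4-yl acetate
Conditions: Ac2O, pyridine, DMAP (cat.), CH2Cl2, 0 °C → rt
Reagents that add atoms: acetic anhydride, CC(=O)OC(C)=O
Why: Nucleophilic catalysis by DMAP acetylates the secondary allylic alcohol (esterification) without touching the stereocentre or the chlorodiene.

Step 6
Reactants: 10 (4S)-3-[(Z)-chloromethylidene]-7-methylocta-1,6-dien-4-yl acetate
Product: 13 (1S,3R,5R)-5-bromo-2-[(Z)-2-bromoethylidene]-3-chloro-4,4-dimethylcyclohexyl acetate (target), via bromonium bromide 11 (not isolated), via allyl cation bromide 12 (not isolated)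
Conditions: Br2 (1.0 equiv, slow addition), HFIP (1,1,1,3,3,3-hexafluoropropan-2-ol)/CH2Cl2 (3:1, 0.02 M), −20 → 0 °C, dark
Reagents that add atoms: bromine, BrBr
Why: Br2 forms the bromonium ion 11 at the electron-rich trisubstituted alkene (the chlorine-deactivated diene is spared), the chlorine-bearing diene terminus attacks its tertiary carbon through a chair transition state to give the allyl cation 12, and bromide caps the primary terminus of that cation, so the net change is a 1,6-addition of Br2 with ring closure. The closest known reaction type is the bromonium-induced cation–olefin cyclization of 1,5-dienes (run with reagents such as TBCO, Et2SBr·SbCl5Br or NBS in HFIP), joined to the capture of an allyl cation by bromide familiar from 1,4-addition of Br2 to dienes; it retraces the presumed biogenesis of ochtodanes from myrcene. The cyclohexane closes 6-endo-trig at the chloroalkene with anti, Markovnikov opening of the bromonium ion. C5 follows from that anti opening (Br equatorial), C3 from the Z geometry of the chloroalkene (the substituent cis to the chain, Cl, becomes axial), and the existing C1 centre, whose acetoxy group must lie equatorial to avoid a syn-axial contact with that chlorine, selects the bromonium diastereomer that closes, so Br ends cis and Cl trans to OAc. The step needs ring closure to outpace bromide return and proton loss, which HFIP should secure by solvating bromide and re-ionizing any 1,2-dibromide with bromine participation, and it needs the Z ethylidene, which is favoured in the transition state and at equilibrium because only this geometry keeps CH2Br away from the equatorial acetoxy group (allylic 1,3-strain).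

Compound list
1 | 4-methylpent-3-enoic acid | CC(C)=CCC(=O)O | starting material
2 | 1-(4-methylpent-3-enoyl)imidazole | CC(C)=CCC(=O)n1ccnc1 | intermediate
3 | N-methoxy-N,4-dimethylpent-3-enamide | CON(C)C(=O)CC=C(C)C | intermediate
4 | bromomagnesium hemiaminal (tetrahedral adduct of 3 and the ethynyl Grignard reagent) | C#CC(CC=C(C)C)(O[Mg]Br)N(C)OC | intermediate
5 | 6-methylhept-5-en-1-yn-3-one | C#CC(=O)CC=C(C)C | intermediate
6 | borinate ester: (S)-6-methylhept-5-en-1-yn-3-yl 9-borabicyclo[3.3.1]nonan-9-yl ether | C#C[C@@H](OB1C2CCCC1CCC2)CC=C(C)C | intermediate
7 | (S)-6-methylhept-5-en-1-yn-3-ol | C#C[C@@H](O)CC=C(C)C | intermediate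
8 | dienylmagnesium alkoxide (Mg on the terminal alkene carbon, cis to the carbinol carbon) | Br[Mg]O[C@@H](CC=C(C)C)/C(C=C)=C\[Mg]Br | intermediate
9 | (4S)-3-[(Z)-chloromethylidene]-7-methylocta-1,6-dien-4-ol | O[C@@H](CC=C(C)C)/C(C=C)=C\Cl | intermediate
10 | (4S)-3-[(Z)-chloromethylidene]-7-methylocta-1,6-dien-4-yl acetate | CC(=O)O[C@@H](CC=C(C)C)/C(C=C)=C\Cl | intermediate
11 | bromonium bromide of 10 (bromonium ion on the 6,7-alkene) | CC(=O)O[C@@H](C[C@H]1[Br+]C1(C)C)/C(C=C)=C\Cl.[Br-] | intermediate
12 | allyl cation bromide (cyclized tertiary allyl cation) | CC(=O)O[C@H]1C[C@@H](Br)C(C)(C)[C@H](Cl)[C+]1C=C.[Br-] | intermediate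
13 | (1S,3R,5R)-5-bromo-2-[(Z)-2-bromoethylidene]-3-chloro-4,4-dimethylcyclohexyl acetate | CC(=O)O[C@H]1C[C@@H](Br)C(C)(C)[C@H](Cl)/C1=C\CBr | target

Total step count: 6. Longest linear sequence: 6 steps (1 to 13).

Steps most likely to fail

Step 6. Return of bromide to the bromonium ion (plain 1,2-addition) or proton loss from the cations may outrun ring closure onto the weakly nucleophilic chlorodiene, and discrimination between the two alkene faces by the remote acetoxy centre may be incomplete. The fallback sets out from 10 and comes back at 13; it separates ring closure from the introduction of the allylic bromide. Et2SBr·SbCl5Br in MeNO2 at −25 °C, a bromonium source without free bromide, should close the ring, and an aqueous NaHCO3 quench hydrates the cyclized cation to the tertiary vinyl carbinol (1S,2S,3S,5R)-5-bromo-3-chloro-2-ethenyl-2-hydroxy-4,4-dimethylcyclohexyl acetate F1. F1 is drawn as the cis-hydroxy acetate with the acetyl group on the secondary oxygen; its carbinol configuration is lost in the next operation. PBr3 in Et2O at 0 °C then converts the tertiary allylic alcohol into the primary allylic bromide by SN2′ displacement (as in linalool to geranyl bromide), which gives 13.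

Step 4. Metalation of the acetylenic C–H, syn or regioisomeric addition, or sluggish chlorination of the alkenylmagnesium may erode the yield or the alkene geometry. The fallback sets out from 7 and comes back at 9. The same alkenylmagnesium 8 is quenched with I2, the classical outcome of this carbomagnesiation, to give (4S)-3-[(Z)-iodomethylidene]-7-methylocta-1,6-dien-4-ol F2. The iodide is then exchanged for chloride with retention of geometry by CuCl in NMP at 110 °C (alkenyl halide exchange), so that chlorine no longer has to be delivered to a carbon–magnesium bond.

Step 2. Conjugate addition of the released hydroxylamine to the terminal ynone, or migration of the β,γ double bond into conjugation, may consume the ketone. The fallback sets out from 3 and comes back at 7, and avoids the ynone altogether. i-Bu2AlH (THF, −78 °C) reduces 3 to 4-methylpent-3-enal F3, and HC≡CMgBr adds to give racemic 6-methylhept-5-en-1-yn-3-ol F4. Lipase B from Candida antarctica with vinyl acetate is expected, by the Kazlauskas rule with ethynyl as the medium-sized group, to acylate the (S)-enantiomer to (S)-6-methylhept-5-en-1-yn-3-yl acetate F5. F5 is separated from the unreacted (R)-alcohol and methanolysed (K2CO3, MeOH) to 7.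

Further compounds
F1 | step 6 | (1S,2S,3S,5R)-5-bromo-3-chloro-2-ethenyl-2-hydroxy-4,4-dimethylcyclohexyl acetate | CC(=O)O[C@H]1C[C@@H](Br)C(C)(C)[C@H](Cl)[C@]1(O)C=C
F2 | step 4 | (4S)-3-[(Z)-iodomethylidene]-7-methylocta-1,6-dien-4-ol | O[C@@H](CC=C(C)C)/C(C=C)=C\I
F3 | step 2 | 4-methylpent-3-enal | CC(C)=CCC=O
F4 | step 2 | racemic 6-methylhept-5-en-1-yn-3-ol | C#CC(O)CC=C(C)C
F5 | step 2 | (S)-6-methylhept-5-en-1-yn-3-yl acetate | C#C[C@@H](OC(C)=O)CC=C(C)C
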